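Readings and results were computed with constants of no real substance; noise was put on by code.

**Hands off.** Leave the enzyme as it stands and give the second portion on time. Our flask is the summer run.

| flask | substrate | enzyme | remark | time |
|---|---|---|---|---|
| summer | 0.020 M (in portions, 2) | 0.15 µM | the very flask that is asked about, followed so far; portions every 2.5 min |  |
| midnight | 0.020 M (in portions, 2) | 0.075 µM | run made earlier; portions every 2.5 min |  |
| flask | 0.020 M (in portions, 2) | 0.15 µM | the portions of substrate follow each other after 2.5 min, the first at the start | 5.0 min |

- summer (time / s: target / %, substrate / %, isomer of the product / %): 12.0: 13.0, 37.7, 0.8; 25.0: 20.9, 25.3, 0.5; 40.0: 26.9, 19.5, 1.7; 50.0: 29.6, 12.2, 2.6; 60.0: 34.0, 11.9, 4.7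
- midnight (time / min: target / %, substrate / %, isomer of the product / %): 0.417: 13.3, 34.9, 1.1; 1.33: 26.4, 18.8, 3.9; 2.50: 31.2, 8.8, 10.5; 4.00: 51.2, 24.7, 18.0; 5.00: 56.2, 14.5, 26.9

(each reading ± 1 percentage point)

- the species that holds most of what was charged as substrate, at 5.0 min (isomer of the product / target / substrate)
- the largest share itself, whichever of these holds it, in percent of the substrate charged

- a species is counted by the substrate in it: one idle adduct counts as two
- amounts and yields of target count idle adduct and crystals too
- given per volume of solution although it is solid: crystals
- steps thought possible: substrate + enzyme -> target + enzyme; substrate + target <-> idle adduct; target <-> isomer of the product; crystals <-> target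
- in an amount of target, one idle adduct counts as one target
- a reading at the moment of an addition is taken just before it
- percentages count the whole charge, also what has not yet gone in
- a reading or a percentage of substrate is of its free form alone

**Clearing rate.** Take the logarithm of how far a portion's free substrate has fallen, per minute. The midnight run gives 0.695 min⁻¹ for its first portion. The summer flask gives 1.44 min⁻¹, twice that with twice the enzyme, so we read the fall as pseudo-first-order, scaling with enzyme. Midnight's second portion, counted with its remainder, clears at 0.560 min⁻¹, our second-portion clearing rate, more slowly than the first.

**On return.** Scaled to the summer enzyme, these leave 1.55 % of the charge as free substrate before the second portion and 3.13 % at 5.0 min.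

**The forecast.** It names target at 61 %, between 56 % and 67 %: “Mass balances close to within a few percent, so the adduct is minor.” It puts free substrate at 5.0 min at 1 to 2 percent, where we reckon 3.13 %.

**The flask.** It gives target at 62.4 %, isomer of the product 32.7 % and substrate 4.03 %.

    substrate + enzyme → target + enzyme, rate k1*[substrate]*[enzyme]/(1 + ([substrate]/Km1) + ([target]/Kp1)) (8.70 mM, 8.10 mM, k = 3.40 × 10⁵ L mol⁻¹ s⁻¹)
    substrate + target ⇌ idle adduct, settled at all times (K = 18.0 L mol⁻¹)
    target ⇌ isomer of the product (K = 0.890, k = 0.00440 s⁻¹)
    crystals ⇌ target, rate k4*(cs4 - [target]) while solid is left; crystals form when [target] > cs4 (solubility = 18.0 mM, k = 0.260 s⁻¹)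

**Two clocks.** Our clearing rate gives substrate a half-life of 0.619 min, shorter than the 1.24 min relaxation half-life of target and isomer of the product, itself short against 5.0 min. In a neighbour flask with 0.0370 µM of enzyme, the two clearing rates leave 35.7 % as free substrate. That neighbour flask holds 34 % of free substrate, with target at 43.4 %, below the low end of the forecast's range, 56 %.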